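All runs were generated by integration with constants of no real substance; scatter was added.

If a substrate falls by first order, its logarithm falls on a straight line, and at a like level of dissolved gas one number can be carried from flask to flask. I looked for that number here.

the same everywhere: gas phase 110 mM (held)
- green: substrate 0.095 M; run made earlier
- blue: substrate 0.38 M; run made earlier
- flask: substrate 0.19 M; time 15 min

| run | time / min | target / % | substrate / % |
|---|---|---|---|
| green | 3.00 | 19.3 | 80.9 |
| green | 6.00 | 34.6 | 63.6 |
| green | 10.0 | 53.4 | 46.9 |
| green | 12.0 | 59.1 | 40.0 |
| green | 15.0 | 68.2 | 31.4 |
| green | 20.0 | 77.9 | 21.1 |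
| blue | 1.33 | 7.9 | 93.2 |
| blue | 2.50 | 15.0 | 84.5 |
| blue | 4.00 | 23.2 | 76.3 |
| blue | 6.00 | 34.5 | 65.6 |
| blue | 10.0 | 51.7 | 47.8 |
| blue | 20.0 | 77.1 | 21.8 |

(standard deviation of a reading: 0.5 percentage points)

- at the start none of the gas phase is in solution

* amount of target in the flask at 15 min, in percent of the substrate charged
* amount of substrate in the flask at 15 min, in percent of the substrate charged
* concentration of dissolved gas at 15 min, in M

The first setting was the substrate. By hand, more substrate under a held gas phase could draw dissolved gas down and slow the fall, so I took logarithms of the substrate readings from 10.0 min to 20.0 min and reckoned the time per power of ten: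

green run: 28.8 min

blue run: 29.3 min

A factor of 4.00 in substrate moved this by 0.500 min. The flask's charge was twice the green run's and half the blue run's, so I took the mean, 29.1 min, as the decade time, the time in which substrate falls by one power of ten. This is a pseudo-first-order fall, as long as dissolved gas holds steady.

The second setting was time, which acts through the exponent. I started from the mean reading at 10.0 min:

substrate in the flask at 15 min: 47.3% lowered by 0.172 powers of ten, giving 31.9%

In the green run at 15.0 min, target and substrate summed to 99.6%, so I put target in the flask at 68.1%.

The gas phase was held alike in all three, so there was nothing to turn. The straight line met the full charge at 0.558 min, a delay much shorter than 15 min, and I put dissolved gas close under 0.11 M.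

The forecast gave 67.9% target, 32.1% substrate and 0.107 M dissolved gas, noting that “Both runs show nearly the same percent-versus-time curve despite a fourfold change in substrate”.

The flask gave 67.8% target, 32.2% substrate and 0.108 M dissolved gas, which put my substrate 0.30 percentage points low.

    gas phase ⇌ dissolved gas, rate k1*(csat - [dissolved gas]) (kL = 0.0620 s⁻¹)
    substrate + dissolved gas → target (k = 0.0120 L mol⁻¹ s⁻¹)
    2 dissolved gas → self-condensation product (k = 0.00260 L mol⁻¹ s⁻¹)

In the flask at 2.59 min, dissolved gas had a half-life of 6.0 min by turning into target, against a half-time of 0.186 min for its approach to saturation from the gas phase. In the flask it stood at 0.106 M at 3.75 min and 0.108 M at 15 min.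

Read the same flask at 40 min. The decade time leaves 1.03 powers of ten below the 47.3% of 10.0 min, which gives 4.42% substrate. The computed flask holds 4.58% substrate and 95.4% target.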